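The readings were computed on assumed constants, noise included.

Begin at the late readings and walk back: midnight holds 15.7% target at 40.0 min, dusk already 82.6% at 20.0 min. Divide each by its time to get mean rates of 0.00392 min⁻¹ and 0.0413 min⁻¹ of the charge.

| setting | midnight | dusk | delta | beta | eta | theta | alpha |
|---|---|---|---|---|---|---|---|
| starting material | 0.10 M | 0.10 M | 0.10 M | 0.10 M | 0.10 M | 0.10 M | 0.10 M |
| solid second substrate | 2.5 equiv | 2.5 equiv | 2.50 equiv | 2.50 equiv | 2.50 equiv | 2.50 equiv | 2.50 equiv |
| free enzyme | 0.0015 mol% | 0.033 mol% | 0.0025 mol% | 0.005 mol% | 0.01 mol% | 0.02 mol% | 0.04 mol% |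
| remark | run made earlier | run made earlier |  |  |  |  |  |
| time |  |  | 40 min | 40 min | 40 min | 40 min | 40 min |

| run | time / min | target / % | starting material / % |
|---|---|---|---|
| midnight | 3.00 | 0 | 98.3 |
| midnight | 6.00 | 1.4 | 98.5 |
| midnight | 12.0 | 4.3 | 96.7 |
| midnight | 20.0 | 7.8 | 92.8 |
| midnight | 40.0 | 15.7 | 84.4 |
| dusk | 3.00 | 9.6 | 90.2 |
| dusk | 6.00 | 23.2 | 77.3 |
| dusk | 12.0 | 50.3 | 49.1 |
| dusk | 20.0 | 82.6 | 17.3 |
| dusk | 40.0 | 99.7 | 1.4 |

(scatter of a reading: 0.5 percentage points)

- what was read earlier has a scatter of 0.5 percentage points, one standard deviation
- at the start none of the solid second substrate is in solution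
- "hardly changes" means that all values lie within two and a half points (for a concentration: within two and a half percent of the largest)

- amount of target at the end, in percent of the starting material charged for delta, beta, eta, theta, alpha, in this order
- how that number moves from the first to the last of them (hardly changes / rises, then falls / falls, then rises / rises all the way / falls all the way)

Loading rose 22.0-fold between the runs, the rate 10.5-fold. Dusk's 0.478 is therefore its return, the mean rate per unit of loading set against midnight's.

Now assume that rate against loading starts from zero and bends one way. Return then falls with loading, so midnight's return gives a ceiling: 26.2% for delta, 52.3% for beta, and for eta 105%, which passes the charge and so says nothing. The straight chord from midnight to dusk gives a floor: 20.4%, 32.3% and 56.0%. For theta the chord reaches the whole charge at 38.6 min, inside 40 min, and dusk's tail bends, so expect theta close to complete. Alpha carries more loading than dusk, so expect at least dusk's 99.7%. Two runs and the origin take the hand no further.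

The forecast, reasoning “so the rate is less than proportional to enzyme”, gives 25%, 45%, 78%, 99.5% and 99.7%, rises all the way. Its delta lies under the ceiling and over the floor, as does its beta, and its eta stands above the floor.

The flasks give 24.9%, 45.9%, 76.2%, 97.9% and 100%, rises all the way, so the forecast held.

    starting material + free enzyme ⇌ first complex (K = 13.0 L mol⁻¹, k = 7490 L mol⁻¹ s⁻¹)
    first complex → loaded enzyme + first product (k = 12.4 s⁻¹)
    second substrate + loaded enzyme ⇌ second complex (K = 4.10 L mol⁻¹, k = 5630 L mol⁻¹ s⁻¹)
    second complex → free enzyme + target (k = 134 s⁻¹)
    second substrate + first product ⇌ idle adduct, settled at all times (K = 12.6 L mol⁻¹)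
    first product → by-product carried off (k = 0.00186 s⁻¹)
    solid second substrate ⇌ second substrate, rate k7*(cs7 - [second substrate]) while solid is left; crystals form when [second substrate] > cs7 (solubility = 35.0 mM, k = 0.00309 s⁻¹)

The pairing of second substrate with first product, 0.00218 M of idle adduct in delta at 40.0 min, makes no difference worth reading to delta's target. Reckon the return again: delta's is 0.952, beta's 0.877, and eta's 0.728, in eta with c(second substrate) at 0.0262 M at 40.0 min, lower than delta's 0.0314 M at that time.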